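The route rests on disconnecting C1–C10. C7, the methyl-bearing quaternary carbon shared by the five- and seven-membered rings, has carbinol carbon C6 and ring-fusion carbon C1 as neighbours. Both can be traced back to carbonyls, so C7 is the hidden symmetry centre of a 2-methylcycloheptane-1,3-dione that carries a three-carbon aldehyde arm (C8–C10). An enantiopure triazolium carbene makes the aldehyde carbon nucleophilic and directs it to one of the two mirror-related ring ketones: one operation closes the cyclopentanone, fixes C7 and leaves three different oxygens (C1–OH, C6=O, C10=O). All later centres are set by substrate control.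

Key step: step 3

Atom labels: C1 ring-fusion CH, C2 the ester-bearing carbon, C3 ring CH2, C4 the methylidene-bearing ring carbon, C5 and C6 the two carbinol carbons, C7 the quaternary methyl carbon, C8 and C9 the cyclopentane CH2 groups, C10 the isopropyl carbinol. These labels serve as locants in all bicyclo[5.3.0]decane names below; β is the face carrying the C7 methyl, α the other face.

In step 3, the catalyst enantiomer that gives the (3aS,8aR) ketol is meant.

Step 1
Reactants: 1 cycloheptane-1,3-dione; 2 iodomethane
Product: 3 2-methylcycloheptane-1,3-dione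
Conditions: K2CO3, acetone, reflux
Reagents that add atoms: none
Why: Base-mediated C-alkylation (SN2 on iodomethane) of the 1,3-diketone enolate, the usual entry to 2-alkylcycloalkane-1,3-diones; no stereocentre is created.

Step 2
Reactants: 3 2-methylcycloheptane-1,3-dione; 4 acrolein
Product: 5 3-(1-methyl-2,7-dioxocycloheptyl)propanal
Conditions: Et3N (10 mol%), CH2Cl2, 0 °C to rt
Reagents that add atoms: none
Why: Amine-catalysed Michael addition of the acidic C–H between the two carbonyls to acrolein, a known reaction of 2-alkylcycloalkane-1,3-diones; the new quaternary carbon (future C7) is still achiral because the ring is symmetric.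

Step 3
Reactants: 5 3-(1-methyl-2,7-dioxocycloheptyl)propanal
Product: 6 cis-fused ketol (3aS,8aR)-8a-hydroxy-3a-methylhexahydroazulene-1,4(2H,5H)-dione (1β-hydroxy-7β-methylbicyclo[5.3.0]decane-6,10-dione)
Conditions: cis-2-(pentafluorophenyl)-5a,10b-dihydro-4H,6H-indeno[2,1-b][1,2,4]triazolo[4,3-d][1,4]oxazin-2-ium tetrafluoroborate (15 mol%, antipode chosen for the C7 configuration of 6), Et3N (15 mol%), toluene, rt
Reagents that add atoms: none
Why: The carbene released from the triazolium salt adds to the aldehyde carbon C10 and a proton shift gives the nucleophilic enaminol (Breslow intermediate), whose carbon attacks a ring carbonyl before the catalyst is expelled, leaving the C10 ketone and the tertiary C1 alcohol. The closest known reaction is the carbene-catalysed desymmetrising crossed benzoin of 2-substituted 2-(3-oxopropyl)cycloalkane-1,3-diones with five- and six-membered rings, and the seven-membered dione extends it by one ring size. The cyclopentane ring (C1, C7, C8, C9, C10) closes by a 5-exo-trig addition to the C=O bond. C7 becomes stereogenic through the choice between the two enantiotopic ketones, which is made by the aminoindanol backbone and the N-aryl group of the catalyst; the configuration at C1 follows from the three-atom tether, which can reach the carbonyl only from the face that puts the new hydroxyl cis to the C7 methyl. The step needs the benzoin pathway to win over aldol closure and aldehyde self-condensation, which should be secured by the weak amine base, by the quaternary C7 (no enolisation between the carbonyls) and by fast carbene addition to the unhindered aldehyde.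

Step 4
Reactants: 6 cis-fused ketol
Product: 7 (S)-3a-methyl-3,3a,6,7-tetrahydroazulene-1,4(2H,5H)-dione (7β-methylbicyclo[5.3.0]dec-1(2)-ene-6,10-dione)
Conditions: Burgess reagent (methyl N-(triethylammoniosulfonyl)carbamate), toluene, 50 °C
Reagents that add atoms: none
Why: Burgess dehydration (thermal syn-elimination) of the tertiary alcohol; C2 is the only neighbour with hydrogen (C7 is quaternary, C10 a carbonyl), so only the C1=C2 enone can form, and the C1 centre is erased on purpose while C7 is untouched.

Step 5
Reactants: 7 enedione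
Product: 8 10β-hydroxy-10α-isopropyl-7β-methylbicyclo[5.3.0]dec-1(2)-en-6-one
Conditions: i-PrMgCl, CeCl3, THF, −78 °C; aq. NH4Cl
Reagents that add atoms: isopropylmagnesium chloride, CC(C)[Mg]Cl
Why: Organocerium 1,2-addition, which is non-basic and does not add in a conjugate sense; the C10 carbonyl of the alkylidenecyclopentanone should be attacked in preference to the C6 ketone, which is shielded by the adjacent quaternary C7, and the reagent is expected on the α face, away from the C7 methyl, so that isopropyl is α and hydroxyl β.

Step 6
Reactants: 8 tertiary allylic alcohol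
Product: 9 1β,2β-epoxy-10β-hydroxy-10α-isopropyl-7β-methylbicyclo[5.3.0]decan-6-one
Conditions: VO(acac)2 (5 mol%), t-BuOOH, CH2Cl2, 0 °C to rt
Reagents that add atoms: tert-butyl hydroperoxide, CC(C)(C)OO
Why: Vanadium-catalysed hydroxyl-directed epoxidation of an allylic alcohol: the metal-bound peroxide is delivered from the C10 oxygen, so the epoxide forms on the β face of C1=C2, syn to the hydroxyl.

Step 7
Reactants: 9 β-epoxy alcohol
Product: 10 1α-H,2β,10β-dihydroxy-10α-isopropyl-7β-methylbicyclo[5.3.0]decan-6-one (trans-fused)
Conditions: (C5H5)2TiCl2, Zn, THF, rt; then 9, 1,4-cyclohexadiene, rt; aq. NaH2PO4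
Reagents that add atoms: none
Why: Titanocene-mediated reductive epoxide opening: (C5H5)2TiCl cleaves the C1–O bond to the tertiary C1 radical (anti-Markovnikov alcohol), and 1,4-cyclohexadiene should transfer hydrogen to the α face of C1 because the β face is blocked by the neighbouring titanium alkoxide at C2, the C10 oxygen and the C7 methyl, which sets the trans ring fusion.

Step 8
Reactants: 10 2β,10β-diol
Product: 11 1α-H,10β-hydroxy-10α-isopropyl-7β-methylbicyclo[5.3.0]decane-2,6-dione
Conditions: Dess–Martin periodinane, pyridine, CH2Cl2, 0 °C to rt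
Reagents that add atoms: none
Why: Dess–Martin oxidation of the only secondary alcohol under mild buffered conditions that should neither epimerise C1 nor trigger retro-aldol cleavage of the β-hydroxy ketone; the tertiary C10 alcohol is inert.

Step 9
Reactants: 11 hydroxy diketone
Product: 12 1α-H,2α,10β-dihydroxy-10α-isopropyl-7β-methylbicyclo[5.3.0]decan-6-one
Conditions: Me4NBH(OAc)3, MeCN/AcOH (1:1), −20 °C
Reagents that add atoms: none
Why: Evans–Saksena reduction of a β-hydroxy ketone: boron binds the C10 oxygen and passes hydride to the β face of the C2 carbonyl through a six-membered transition state, giving the α (1,3-anti) alcohol, while the C6 ketone has no suitably placed hydroxyl and is left alone.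

Step 10
Reactants: 12 2α,10β-diol; 13 isovaleric anhydride
Product: 14 1α-H,10β-hydroxy-10α-isopropyl-7β-methyl-2α-(3-methylbutanoyloxy)bicyclo[5.3.0]decan-6-one
Conditions: DMAP (10 mol%), Et3N, CH2Cl2, rt
Reagents that add atoms: none
Why: DMAP-catalysed acyl transfer to the secondary C2 hydroxyl; the tertiary C10 hydroxyl does not react under these conditions and no stereocentre is affected.

Step 11
Reactants: 14 ester ketone
Product: 15 1α-H,10β-hydroxy-10α-isopropyl-7β-methyl-2α-(3-methylbutanoyloxy)bicyclo[5.3.0]dec-4-en-6-one
Conditions: IBX, DMSO/toluene, 70 °C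
Reagents that add atoms: none
Why: IBX dehydrogenation of a ketone by way of its enol; the quaternary C7 leaves C5 as the only enolisable position, so the C4=C5 enone is the single product.

Step 12
Reactants: 15 C4=C5 enone
Product: 16 4β,5β-epoxide of 15 (epoxy ketone)
Conditions: 30% H2O2, NaOH (cat.), MeOH, 0 °C
Reagents that add atoms: hydrogen peroxide, OO
Why: Weitz–Scheffer epoxidation (conjugate addition of hydroperoxide, then ring closure) of the enone; the epoxide configuration (β drawn) is without consequence because C5 becomes sp2 and C4 a carbonyl in the next two steps.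

Step 13
Reactants: 16 epoxy ketone
Product: 18 1α-H,4β,10β-dihydroxy-10α-isopropyl-7β-methylbicyclo[5.3.0]dec-5-en-2α-yl 3-methylbutanoate, via epoxy hydrazone 17 (not isolated)
Conditions: N2H4·H2O, AcOH (cat.), MeOH, 0 °C to rt
Reagents that add atoms: none
Why: Wharton transposition: epoxy hydrazone 17 opens the epoxide and loses nitrogen, which moves the oxygen from C6 to C4 and the double bond to C5=C6 (the C4 configuration is immaterial).

Step 14
Reactants: 18 C4 allylic alcohol
Product: 19 1α-H,10β-hydroxy-10α-isopropyl-7β-methyl-2α-(3-methylbutanoyloxy)bicyclo[5.3.0]dec-5-en-4-one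
Conditions: MnO2, CH2Cl2, rt
Reagents that add atoms: none
Why: MnO2 oxidation of the allylic alcohol to the enone under neutral conditions, chosen because the C2 ester is now β to a carbonyl and would eliminate with base.

Step 15
Reactants: 19 C5=C6 enone
Product: 20 1α-H,5α,6α,10β-trihydroxy-10α-isopropyl-7β-methyl-2α-(3-methylbutanoyloxy)bicyclo[5.3.0]decan-4-one
Conditions: OsO4 (5 mol%), NMO, acetone/H2O, rt
Reagents that add atoms: N-methylmorpholine N-oxide, C[N+]1([O-])CCOCC1; water, O
Why: Catalytic OsO4/NMO syn-dihydroxylation of C5=C6; the osmium reagent should approach anti to the pseudo-axial methyl on the allylic quaternary C7, so both new hydroxyls are α, cis to each other and trans to the methyl.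

Step 16
Reactants: 20 keto diol
Product: 21 5α,6α-O-isopropylidene derivative of 20
Conditions: Me2C(OMe)2, PPTS (cat.), CH2Cl2, rt
Reagents that add atoms: 2,2-dimethoxypropane, COC(C)(C)OC
Why: Acid-catalysed acetal exchange on the cis-1,2-diol, which also masks the α-hydroxy ketone against epimerisation and retro-aldol cleavage.

Step 17
Reactants: 21 acetonide ketone
Product: 22 1α-H,10β-hydroxy-10α-isopropyl-5α,6α-isopropylidenedioxy-7β-methyl-4-methylidenebicyclo[5.3.0]decan-2α-yl 3-methylbutanoate
Conditions: Zn, CH2Br2, TiCl4, THF, 5 °C (reagent aged); then 21, CH2Cl2, rt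
Reagents that add atoms: dibromomethane, BrCBr
Why: Takai–Lombardo methylenation, a non-basic titanium–zinc carbonyl olefination that does not touch esters and avoids both β-elimination of the C2 ester and epimerisation at C5.

Step 18
Reactants: 22 methylidene acetonide
Product: 23 target CNP0204264.1, 1α-H,5α,6α,10β-trihydroxy-10α-isopropyl-7β-methyl-4-methylidenebicyclo[5.3.0]decan-2α-yl 3-methylbutanoate
Conditions: AcOH/H2O (4:1), 40 °C
Reagents that add atoms: none
Why: Mild aqueous acid hydrolysis of the isopropylidene acetal; the ester, the tertiary alcohol and the allylic system should survive and no stereocentre is touched.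

Compound list
1 | cycloheptane-1,3-dione | O=C1CCCCC(=O)C1 | starting material
2 | iodomethane | CI | starting material
3 | 2-methylcycloheptane-1,3-dione | CC1C(=O)CCCCC1=O | intermediate
4 | acrolein (prop-2-enal) | C=CC=O | starting material
5 | 3-(1-methyl-2,7-dioxocycloheptyl)propanal | O=CCCC1(C)C(=O)CCCCC1=O | intermediate
6 | (3aS,8aR)-8a-hydroxy-3a-methylhexahydroazulene-1,4(2H,5H)-dione; cis-fused ketol, C1–OH and C7–CH3 both β, ketones at C6 and C10 | C1CC[C@@]2(O)[C@](C)(CCC2=O)C(=O)C1 | intermediate
7 | (S)-3a-methyl-3,3a,6,7-tetrahydroazulene-1,4(2H,5H)-dione; C1=C2 conjugated with the C10 ketone, C6 ketone | C1CC=C2[C@](C)(CCC2=O)C(=O)C1 | intermediate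
8 | 10β-hydroxy-10α-isopropyl-7β-methylbicyclo[5.3.0]dec-1(2)-en-6-one | C1CC=C2[C@](C)(CC[C@@]2(O)C(C)C)C(=O)C1 | intermediate
9 | 1β,2β-epoxy-10β-hydroxy-10α-isopropyl-7β-methylbicyclo[5.3.0]decan-6-one | C1C[C@H]3O[C@@]32[C@](C)(CC[C@@]2(O)C(C)C)C(=O)C1 | intermediate
10 | 1α-H,2β,10β-dihydroxy-10α-isopropyl-7β-methylbicyclo[5.3.0]decan-6-one (trans-fused) | C1C[C@@H](O)[C@@H]2[C@](C)(CC[C@@]2(O)C(C)C)C(=O)C1 | intermediate
11 | 1α-H,10β-hydroxy-10α-isopropyl-7β-methylbicyclo[5.3.0]decane-2,6-dione | C1CC(=O)[C@@H]2[C@](C)(CC[C@@]2(O)C(C)C)C(=O)C1 | intermediate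
12 | 1α-H,2α,10β-dihydroxy-10α-isopropyl-7β-methylbicyclo[5.3.0]decan-6-one | C1C[C@H](O)[C@@H]2[C@](C)(CC[C@@]2(O)C(C)C)C(=O)C1 | intermediate
13 | isovaleric anhydride (3-methylbutanoic anhydride) | CC(C)CC(=O)OC(=O)CC(C)C | starting material
14 | 1α-H,10β-hydroxy-10α-isopropyl-7β-methyl-2α-(3-methylbutanoyloxy)bicyclo[5.3.0]decan-6-one | C1C[C@H](OC(=O)CC(C)C)[C@@H]2[C@](C)(CC[C@@]2(O)C(C)C)C(=O)C1 | intermediate
15 | C4=C5 enone, 1α-H,10β-hydroxy-10α-isopropyl-7β-methyl-2α-(3-methylbutanoyloxy)bicyclo[5.3.0]dec-4-en-6-one | C=1C[C@H](OC(=O)CC(C)C)[C@@H]2[C@](C)(CC[C@@]2(O)C(C)C)C(=O)C=1 | intermediate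
16 | 4β,5β-epoxide of 15 (C6 ketone) | O1[C@H]2C[C@H](OC(=O)CC(C)C)[C@@H]3[C@](C)(CC[C@@]3(O)C(C)C)C(=O)[C@@H]12 | intermediate
17 | C6 hydrazone of 16 (not isolated) | O1[C@H]2C[C@H](OC(=O)CC(C)C)[C@@H]3[C@](C)(CC[C@@]3(O)C(C)C)C(=NN)[C@@H]12 | intermediate
18 | 1α-H,4β,10β-dihydroxy-10α-isopropyl-7β-methylbicyclo[5.3.0]dec-5-en-2α-yl 3-methylbutanoate | O[C@H]1C[C@H](OC(=O)CC(C)C)[C@@H]2[C@](C)(CC[C@@]2(O)C(C)C)C=C1 | intermediate
19 | C5=C6 enone, 1α-H,10β-hydroxy-10α-isopropyl-7β-methyl-2α-(3-methylbutanoyloxy)bicyclo[5.3.0]dec-5-en-4-one | O=C1C[C@H](OC(=O)CC(C)C)[C@@H]2[C@](C)(CC[C@@]2(O)C(C)C)C=C1 | intermediate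
20 | 1α-H,5α,6α,10β-trihydroxy-10α-isopropyl-7β-methyl-2α-(3-methylbutanoyloxy)bicyclo[5.3.0]decan-4-one | O=C1C[C@H](OC(=O)CC(C)C)[C@@H]2[C@](C)(CC[C@@]2(O)C(C)C)[C@H](O)[C@@H]1O | intermediate
21 | 5α,6α-O-isopropylidene derivative of 20 | O=C1C[C@H](OC(=O)CC(C)C)[C@@H]2[C@](C)(CC[C@@]2(O)C(C)C)[C@@H]3OC(C)(C)O[C@H]13 | intermediate
22 | 4-methylidene analogue of 21 (5α,6α-acetonide of the target) | C=C1C[C@H](OC(=O)CC(C)C)[C@@H]2[C@](C)(CC[C@@]2(O)C(C)C)[C@@H]3OC(C)(C)O[C@H]13 | intermediate
23 | CNP0204264.1, 1α-H,5α,6α,10β-trihydroxy-10α-isopropyl-7β-methyl-4-methylidenebicyclo[5.3.0]decan-2α-yl 3-methylbutanoate | C=C1C[C@H](OC(=O)CC(C)C)[C@@H]2[C@](C)(CC[C@@]2(O)C(C)C)[C@H](O)[C@@H]1O | target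

Total step count: 18. Longest linear sequence: 18 steps (the route is fully linear from 1 to 23).

Steps most likely to fail

Step 3 (key step). With the larger, more flexible seven-membered ring the catalyst may discriminate the two enantiotopic carbonyls poorly, so that the ketol forms with low enantiomeric purity. The fallback sets out from 5 and comes back at 6: the closure is run with an achiral carbene (3-benzyl-5-(2-hydroxyethyl)-4-methylthiazolium chloride, Et3N, EtOH), which should give 6 together with its mirror image, the enantiomer of 6 F1; the two are separated by preparative chromatography on a chiral stationary phase and the route continues with 6.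

Step 5. The organocerium reagent may also add to, or enolise, the C6 ketone, that is, chemoselectivity between the two carbonyls may be lost. The fallback sets out from 7 and comes back at 8: the saturated C6 ketone is ketalised first (ethylene glycol, TsOH, benzene, Dean–Stark; the conjugated C10 carbonyl is much slower to ketalise), giving the C6 dioxolane of the enedione F2. i-PrMgCl/CeCl3 then meets a single carbonyl and should give the C6 dioxolane of the allylic alcohol F3. PPTS in wet acetone at rt removes the ketal without ionising the tertiary allylic alcohol and returns 8.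

Step 7. Hydrogen-atom transfer to the planar C1 radical may take place on both faces, so that the cis-fused C1 epimer accompanies 10. The fallback replaces kinetic by thermodynamic control of C1; it sets out from 8 and comes back at 11. Hydroboration–oxidation of 8 (BH3·THF, then NaOH/H2O2) puts oxygen on C2 and hydrogen on C1 and reduces C6 at the same time, giving the cis-fused triol F4 (the all-β isomer expected from attack on the hydroxyl-bearing face is drawn). Hydroboration is not relied on for the ring fusion itself, because its facial course at C1=C2 is uncertain. Dess–Martin oxidation of both secondary alcohols gives the cis-fused hydroxy diketone F5. DBU in CH2Cl2 then equilibrates C1, which is α to the C2 ketone, toward the trans-fused epimer 11; this epimer is expected to be favoured because the C2 branch of the seven-membered ring is no longer cis to the C10 isopropyl group.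

Further compounds
F1 | step 3 | enantiomer of 6, (3aR,8aS)-8a-hydroxy-3a-methylhexahydroazulene-1,4(2H,5H)-dione | C1CC[C@]2(O)[C@@](C)(CCC2=O)C(=O)C1
F2 | step 5 | C6 ethylene ketal (dioxolane) of enedione 7 | C1CC=C2[C@](C)(CCC2=O)C3(OCCO3)C1
F3 | step 5 | C6 ethylene ketal (dioxolane) of allylic alcohol 8 | C1CC=C2[C@](C)(CC[C@@]2(O)C(C)C)C3(OCCO3)C1
F4 | step 7 | cis-fused triol, 1β-H,2β,6β,10β-trihydroxy-10α-isopropyl-7β-methylbicyclo[5.3.0]decane | C1C[C@@H](O)[C@H]2[C@](C)(CC[C@@]2(O)C(C)C)[C@@H](O)C1
F5 | step 7 | cis-fused C1 epimer of 11, 1β-H,10β-hydroxy-10α-isopropyl-7β-methylbicyclo[5.3.0]decane-2,6-dione | C1CC(=O)[C@H]2[C@](C)(CC[C@@]2(O)C(C)C)C(=O)C1
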